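**Retrosynthetic overview**
1. The target is 2',3',4',6,7-pentamethoxyflavone (C20H20O7), a flat molecule with no stereocentre.
2. The key disconnection is C2–C1' (pyranone to ring B). Chromone C2 is an enone β-carbon and a masked aroyl carbon, so it is normally an electrophile. Here it serves as a C2 carbanion (α-alkoxyvinyl = masked acyl anion, β-acylvinyl d3 synthon, held on zinc). It is joined to the ipso carbon of 1-iodo-2,3,4-trimethoxybenzene, which is also an electrophile.
3. The carbanion comes from direct C2–H zincation of unprotected 6,7-dimethoxychromone.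
4. The second disconnection is O1–C2 and C2–C3 of the chromone, leading back to 2-hydroxy-4,5-dimethoxyacetophenone plus a one-carbon amide acetal.
5. Ring order: rings A and B are bought, ring C (pyranone) is closed first, and ring B is attached last.

Assumption: the SMILES contains no stereocentre, stereogenic axis or configured double bond, so the target has only one form and no enantioselective step is needed.

**Step 1**
Reactants: 1 1-(2-hydroxy-4,5-dimethoxyphenyl)ethan-1-one
Product: 3 6,7-dimethoxy-4H-chromen-4-one, via enaminone 2 (not isolated)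
Conditions: DMF-DMA (1.5 equiv), toluene, 100 °C, 3 h; evaporate; AcOH, 110 °C, 1–2 h
Reagents that add atoms: N,N-dimethylformamide dimethyl acetal (DMF-DMA), COC(OC)N(C)C
Why: Amide-acetal condensation at the acidic acetyl CH3 (the hydrogen-bonded phenol is left alone) gives push-pull enaminone 2, and in hot acetic acid the phenol adds to its protonated β-carbon and expels dimethylamine (conjugate addition–elimination, the enaminone route to 3-unsubstituted chromones), closing ring C without creating a stereocentre.

**Step 2**
Reactants: 3 6,7-dimethoxy-4H-chromen-4-one; 4 1-iodo-2,3,4-trimethoxybenzene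
Product: 6 6,7-dimethoxy-2-(2,3,4-trimethoxyphenyl)-4H-chromen-4-one, via chromon-2-ylzinc chloride 5 (not isolated)
Conditions: TMPZnCl·LiCl (2,2,6,6-tetramethylpiperidin-1-ylzinc chloride–lithium chloride, commercial THF solution, 1.3 equiv), THF, 25 °C, 1–2 h, no MgCl2, BF3·OEt2 or other Lewis acid; then 4 (0.9 equiv), Pd(OAc)2 (2 mol %), SPhos (4 mol %), 50 °C, 12 h; aq NH4Cl
Reagents that add atoms: none
Why: C2–H (sp2, next to the ring oxygen, vinylogous to C=O) is the most acidic C–H of 3, so the bulky non-nucleophilic zinc amide removes it by C–H zincation instead of adding to the enone, the covalent C–Zn bond keeps 5 (an α-alkoxyvinyl, i.e. masked aroyl, and β-acylvinyl carbanion at a carbon that is normally an electrophile) from attacking a second chromone or opening the pyranone, and Negishi cross-coupling on zerovalent palladium/SPhos then joins it to the ipso carbon of 4, itself an electrophile, with the aryl methyl ethers and the free ketone inert and no stereocentre formed.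

**Compound list**
1 | 1-(2-hydroxy-4,5-dimethoxyphenyl)ethan-1-one | CC(=O)c1cc(OC)c(OC)cc1O | starting material
2 | (E)-3-(dimethylamino)-1-(2-hydroxy-4,5-dimethoxyphenyl)prop-2-en-1-one | CN(C)/C=C/C(=O)c1cc(OC)c(OC)cc1O | intermediate
3 | 6,7-dimethoxy-4H-chromen-4-one | COc1cc2occc(=O)c2cc1OC | intermediate
4 | 1-iodo-2,3,4-trimethoxybenzene | COc1ccc(I)c(OC)c1OC | starting material
5 | (6,7-dimethoxy-4-oxo-4H-chromen-2-yl)zinc chloride (present as its LiCl complex) | COc1cc2oc([Zn]Cl)cc(=O)c2cc1OC | intermediate
6 | 6,7-dimethoxy-2-(2,3,4-trimethoxyphenyl)-4H-chromen-4-one | COc1cc2oc(-c3ccc(OC)c(OC)c3OC)cc(=O)c2cc1OC | target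

**Totals**
Total step count: 2.
Longest linear sequence: 2 (1 → 3 → 6).

**Steps most likely to fail**
The route has only two steps. Step 2 is therefore listed twice, once for each of its two stages.

Risk 1 – step 2, zincation stage.
- The two donor methoxy groups lower the acidity of C2–H.
- Traces of carbonyl-binding Lewis acid steer TMP-zinc bases to C3.
- C8–H lies between two oxygens.
- Iodolysis or D2O quench of an aliquot will show which position was metalated.

The fallback sets out from 1 and comes back at 6. It fixes the site of the carbanion with a carboxyl group instead of relying on relative acidity. Claisen condensation of 1 with diethyl oxalate (NaOEt, EtOH, reflux) gives ethyl 4-(2-hydroxy-4,5-dimethoxyphenyl)-2,4-dioxobutanoate F1. Conc. HCl/AcOH at reflux closes this to ethyl 6,7-dimethoxy-4-oxo-4H-chromene-2-carboxylate F2 and hydrolyses it in the same pot to 6,7-dimethoxy-4-oxo-4H-chromene-2-carboxylic acid F3. Heating F3 with 4, Ag2CO3 (1.5 equiv), PdCl2 (10 mol %) and AsPh3 in DMSO at 130–150 °C expels CO2 and forms (6,7-dimethoxy-4-oxo-4H-chromen-2-yl)silver F4. This is the same C2 carbanion synthon, and it transmetalates to the arylpalladium iodide to give 6 (decarboxylative cross-coupling). Any protodecarboxylation only returns 3.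

Risk 2 – step 2, coupling stage.
- Compound 4 is electron-rich and ortho-substituted, so oxidative addition and reductive elimination are slow.
- Compound 5 may be protonated or may homocouple in the presence of the liberated amine and zinc salts.

The fallback sets out from 3 and comes back at 6. It replaces the in-flask zinc reagent with a storable boron ate complex made by kinetic lithiation with in situ trapping. Lithium 2,2,6,6-tetramethylpiperidide (LiTMP) is added to 3 and B(OiPr)3 in THF at −78 °C. The short-lived (6,7-dimethoxy-4-oxo-4H-chromen-2-yl)lithium F5 is caught at once as lithium (6,7-dimethoxy-4-oxo-4H-chromen-2-yl)triisopropoxyborate F6. This salt is freed of amine by evaporation and trituration. It is then used in excess (1.5–2 equiv) against 4 in a Suzuki–Miyaura coupling (Pd(OAc)2, XPhos, aq K3PO4, THF, 40 °C) to give 6.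

Risk 3 – step 1.
- DMF-DMA can O-methylate the phenol.
- Ring closure of 2 in AcOH may stall.

The fallback sets out from 1 and comes back at 3. It swaps the amide-acetal chemistry for an ester Claisen formylation. Compound 1 is treated with NaH (3 equiv) and ethyl formate in THF at 0–25 °C. Acid quench gives racemic 2-hydroxy-6,7-dimethoxychroman-4-one F7, the cyclic hemiacetal of the β-ketoaldehyde. Catalytic p-TsOH in toluene at reflux dehydrates it to 3, which removes the hemiacetal stereocentre.

**Further compounds**
F1 | step 2 | ethyl 4-(2-hydroxy-4,5-dimethoxyphenyl)-2,4-dioxobutanoate | CCOC(=O)C(=O)CC(=O)c1cc(OC)c(OC)cc1O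
F2 | step 2 | ethyl 6,7-dimethoxy-4-oxo-4H-chromene-2-carboxylate | CCOC(=O)c1cc(=O)c2cc(OC)c(OC)cc2o1
F3 | step 2 | 6,7-dimethoxy-4-oxo-4H-chromene-2-carboxylic acid | OC(=O)c1cc(=O)c2cc(OC)c(OC)cc2o1
F4 | step 2 | (6,7-dimethoxy-4-oxo-4H-chromen-2-yl)silver | [Ag]c1cc(=O)c2cc(OC)c(OC)cc2o1
F5 | step 2 | (6,7-dimethoxy-4-oxo-4H-chromen-2-yl)lithium | [Li]c1cc(=O)c2cc(OC)c(OC)cc2o1
F6 | step 2 | lithium (6,7-dimethoxy-4-oxo-4H-chromen-2-yl)triisopropoxyborate | [Li+].CC(C)O[B-](OC(C)C)(OC(C)C)c1cc(=O)c2cc(OC)c(OC)cc2o1
F7 | step 1 | 2-hydroxy-6,7-dimethoxychroman-4-one (racemic) | COc1cc2OC(O)CC(=O)c2cc1OC
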